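Two questions stand on one flask.

substrate 0.10 M; partner 0.200 M; time 20 h

- how much of the substrate has reacted by 20 h
- how much product there is at 20 h, in percent of the substrate charged

    substrate + partner → product, rate k1*[substrate]^2*[partner]^0.5 (k1 = 4.13 M⁻¹·⁵ min⁻¹)
    partner → decomposed reagent (k2 = 0.117 min⁻¹)

Partner has two exits, coupling with substrate into product or decomposing, and its half-life by decomposition alone, 0.099 h, is far shorter than the 20 h allowed, so I follow one partner molecule, not the clock. At the start it reaches product with a chance of 44.1%; this share of the coupling rate in both rates together is the fork chance. I let half of the partner, 1.00 equivalent of the substrate charge, go at that chance, which in my estimate turns 44.1% of the substrate. At that point I reckon the fork chance at 25.9%, lower than at the start, and at this chance the other half turns 25.9% in my estimate. I commit to 70.0% for both answers, since substrate's one exit is product.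

The forecast says 68% and 68%, a little below mine, on the grounds that “the substrate stalls near two-thirds conversion”. The simulation gives 66.9% and 66.9%.

In this flask both steps run while partner lasts: half of the coupling turnover is done by 0.0526 h, and at 2.00 h partner, the limiting reagent, stands at 0%, substrate at 33.1% and product at 66.9%. At 200 h product still stands at 66.9%. Decomposition took 1.33 equiv, so the fork chance averaged over this flask is 33.4%, between my two. In the neighbour flask with 0.080 M of partner, the fork chance starts at 55.5%, the same two steps give 42.9%, and that flask reads 44.1%.

All constants were chosen freely; the flask was simulated.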